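Sunday's flask, charged with 17 mM of starting material, turned a smaller share into double product than Friday's with 2.9 mM: 10.2% against 32.0% at 60.0 min. Both had 20 mM of partner. I now have to choose the next charge, so the question is where more starting material stops paying.

| setting | Friday's | Sunday's | grey | ochre | red |
|---|---|---|---|---|---|
| starting material | 2.9 mM | 17 mM | 5.0 mM | 10 mM | 20 mM |
| partner | 20 mM | 20 mM | 20.0 mM | 20.0 mM | 20.0 mM |
| remark | run made earlier | run made earlier |  |  |  |
| time |  |  | 80 min | 80 min | 80 min |

| run | time / min | double product / % | starting material / % |
|---|---|---|---|
| Friday's | 5.00 | 0.7 | 66.3 |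
| Friday's | 8.00 | 2.4 | 52.1 |
| Friday's | 12.0 | 4.3 | 39.4 |
| Friday's | 20.0 | 8.8 | 19.8 |
| Friday's | 30.0 | 14.7 | 9.3 |
| Friday's | 60.0 | 32.0 | 1.3 |
| Sunday's | 4.00 | 0.2 | 73.6 |
| Sunday's | 10.0 | 1.8 | 46.8 |
| Sunday's | 20.0 | 3.9 | 24.5 |
| Sunday's | 30.0 | 5.3 | 14.0 |
| Sunday's | 40.0 | 7.6 | 8.5 |
| Sunday's | 60.0 | 10.2 | 2.6 |

(each reading ± 0.5 percentage points)

* [double product] at the end for grey, ochre, red, in this order
* how that number moves from the first to the last of them (falls, then rises / falls all the way / rises all the way / rises, then falls / hardly changes)

- what was read earlier has a scatter of 0.5 percentage points, one standard deviation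
- "hardly changes" means that all values lie within two and a half points (for a concentration: within two and a half percent of the largest)

Friday's readings give starting material a pseudo-first-order fall of 0.0806 min⁻¹, a half-life of 8.60 min, well inside the 80 min of the coming runs. Double product keeps climbing after that, so I take the fast step as finished, assume it makes a single product and spends partner, and reckon with the partner it leaves free.

On Friday that free [partner] is 17.1 mM by subtraction. This gives my conversion constant, the share of the charge becoming double product per mM of free partner per minute: 3.12 × 10⁻⁴ mM⁻¹ min⁻¹. Sunday's subtraction leaves 3.00 mM, but its reading asks for 5.45 mM. So I estimate the partner spent per unit of starting material charged at 0.856, not a full one.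

With that spending, my row for grey, ochre and red is 1.96 mM, 2.85 mM and 1.44 mM. I therefore charge ochre and leave red.

The forecast gives 1.9 mM, 2.7 mM and 1.5 mM, a row that rises, then falls, and says of red that “the first step eats nearly all the partner”.

The flasks give 1.74 mM, 2.28 mM and 1.87 mM: the row rises, then falls, with ochre on top.

    starting material + partner → single product (k = 0.0670 L mol⁻¹ s⁻¹)
    partner + single product → double product (k = 0.00920 L mol⁻¹ s⁻¹)
    starting material + single product → side product (k = 0.0590 L mol⁻¹ s⁻¹)

Red stands at 1.87 mM through the consumption of partner together with the length of the run: with partner kept at its charge it gives 6.43 mM, and at 800 min it gives 5.13 mM. At 80.0 min red still holds 4.40 mM of partner, and the conversion constant on that amount gives 2.19 mM against the 1.87 mM in the flask. Grey holds 13.7 mM at that time, and the same constant gives 1.71 mM against the 1.74 mM in the flask.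

The earlier runs and the new flask are simulated with constants of no real substance, and the scatter is random.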